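**Strategy.** Numbering: C1H2=C2, C3 (carboxyl C11), C4 (C12H2–C13HO), C5 (formyl C14), ring O19/C15–C18, ketone C9. Everything rests on disconnecting the exocyclic tetrasubstituted enol-ether alkene C5=C15 of the 5,5-dimethyl-2,5-dihydrofuran ring, whose formyl carbon C14 lies trans to O19 – the imprint of anti addition of oxygen and carbon across an alkyne. One palladium-catalysed operation closes that ring (O19–C15) and attaches C14 (C5–C14) as a methyl ester with the target geometry. The precursor is a Z-enynol: the C5≡C15 alkyne joined through the cis C16=C17 alkene to the tertiary C18 carbinol, with C3 and C4 set and C11, C13 and C9 masked.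

Key step: step 16

Remark 1: the rearrangement of step 8 fixes only the relative configuration of C3 and C4; the absolute configuration is secured in step 9 by separating diastereomeric N-acyl oxazolidinones, the (2S,3R) series to be assigned by crystallography of 19 or of a derivative.
Remark 2: C11 is carried as a tert-butyldiphenylsilyl ether (inert in the palladium step, released by fluoride) and is oxidised only after C14 has reached the aldehyde level; racemates are written as both enantiomers joined by a dot.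
Assumption: the target is taken as the open-chain oxo acid drawn; a ring–chain equilibrium with its hydroxy lactone would not change the route.

**Route**

Step 1
Reactants: 1 but-2-yne-1,4-diol
Product: 2 4-[(4-methoxybenzyl)oxy]but-2-yn-1-ol
Conditions: NaH (1 equiv), 4-methoxybenzyl chloride, n-Bu4NI (cat.), THF–DMF, 0 °C → rt, diol in threefold excess
Reagents that add atoms: 4-methoxybenzyl chloride, COc1ccc(CCl)cc1
Why: Williamson etherification of the monoalkoxide of a symmetrical diol used in excess should stop at the monoether.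

Step 2
Reactants: 2 4-[(4-methoxybenzyl)oxy]but-2-yn-1-ol
Product: 4 (Z)-3-iodo-4-[(4-methoxybenzyl)oxy]but-2-en-1-ol, via cyclic alkenylalanate 3 (not isolated)
Conditions: NaAlH2(OCH2CH2OMe)2, THF, 0 °C; then I2, THF, −78 → 0 °C
Reagents that add atoms: iodine, II
Why: Hydroxyl-directed trans-hydroalumination puts hydride on the alkyne carbon next to the carbinol and aluminium on the distal carbon inside a five-membered alanate, and iodinolysis with retention should give the Z-iodide (kept cold to avoid loss of the β-alkoxy group).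

Step 3
Reactants: 4 (Z)-3-iodo-4-[(4-methoxybenzyl)oxy]but-2-en-1-ol
Product: 5 (Z)-tert-butyl({3-iodo-4-[(4-methoxybenzyl)oxy]but-2-en-1-yl}oxy)diphenylsilane
Conditions: t-BuPh2SiCl, imidazole, CH2Cl2, 0 °C → rt
Reagents that add atoms: tert-butyl(chloro)diphenylsilane, CC(C)(C)[Si](Cl)(c1ccccc1)c1ccccc1
Why: Standard imidazole-promoted silylation of a primary alcohol installs the robust ether that will protect C11 up to step 19.

Step 4
Reactants: 5 (Z)-tert-butyl({3-iodo-4-[(4-methoxybenzyl)oxy]but-2-en-1-yl}oxy)diphenylsilane; 6 2-(3-chloropropyl)-2-methyl-1,3-dioxolane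
Product: 9 (E)-tert-butyl{[3-{[(4-methoxybenzyl)oxy]methyl}-6-(2-methyl-1,3-dioxolan-2-yl)hex-2-en-1-yl]oxy}diphenylsilane, via Grignard reagent 7 (not isolated), via alkylzinc chloride 8 (not isolated)
Conditions: 6, Mg, THF, reflux; ZnCl2, THF, 0 °C; then 5, PdCl2(dppf) (cat.), THF, rt → 45 °C
Reagents that add atoms: none
Why: Negishi sp3–sp2 cross-coupling of a primary alkylzinc with an alkenyl iodide proceeds with retention of alkene geometry, the bidentate ligand suppressing β-hydride elimination.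

Step 5
Reactants: 9 (E)-tert-butyl{[3-{[(4-methoxybenzyl)oxy]methyl}-6-(2-methyl-1,3-dioxolan-2-yl)hex-2-en-1-yl]oxy}diphenylsilane
Product: 10 (E)-2-{2-[(tert-butyldiphenylsilyl)oxy]ethylidene}-5-(2-methyl-1,3-dioxolan-2-yl)pentan-1-ol
Conditions: DDQ (1.2 equiv), CH2Cl2–pH 7 phosphate buffer, 0 °C
Reagents that add atoms: none
Why: Oxidative cleavage of the 4-methoxybenzyl ether (benzylic hydride abstraction, hydrolysis of the oxocarbenium ion) should free the C1 hydroxyl while silyl ether, ketal and alkene stay intact under buffered conditions.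

Step 6
Reactants: 11 methyl 4,4-dimethoxybutanoate
Product: 12 4,4-dimethoxybutanoic acid
Conditions: LiOH, THF–H2O, rt; then aq. HCl to pH 4 at 0 °C, used at once
Reagents that add atoms: lithium hydroxide, [Li+].[OH-]
Why: Saponification followed by cold, mild acidification should give the acid without hydrolysing the acetal.

Step 7
Reactants: 10 (E)-2-{2-[(tert-butyldiphenylsilyl)oxy]ethylidene}-5-(2-methyl-1,3-dioxolan-2-yl)pentan-1-ol; 12 4,4-dimethoxybutanoic acid
Product: 13 (E)-2-{2-[(tert-butyldiphenylsilyl)oxy]ethylidene}-5-(2-methyl-1,3-dioxolan-2-yl)pentyl 4,4-dimethoxybutanoate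
Conditions: i-PrN=C=N-i-Pr, 4-(dimethylamino)pyridine (cat.), CH2Cl2, 0 °C → rt
Reagents that add atoms: none
Why: Steglich esterification joins the two fragments under neutral conditions that tolerate acetal, ketal and silyl ether.

Step 8
Reactants: 13 (E)-2-{2-[(tert-butyldiphenylsilyl)oxy]ethylidene}-5-(2-methyl-1,3-dioxolan-2-yl)pentyl 4,4-dimethoxybutanoate
Product: 17 rac-(2S,3R)-3-{[(tert-butyldiphenylsilyl)oxy]methyl}-2-(2,2-dimethoxyethyl)-4-methylidene-7-(2-methyl-1,3-dioxolan-2-yl)heptanoic acid, via lithium enolate 14 (not isolated), via silyl ketene acetal 15 (not isolated), via trimethylsilyl ester 16 (not isolated)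
Conditions: LiN(i-Pr)2, THF, −78 °C; Me3SiCl–Et3N, −78 °C → rt, then 60 °C; aqueous work-up at pH 5
Reagents that add atoms: none
Why: Ireland–Claisen rearrangement, in which kinetic deprotonation gives the E(O)-enolate (C12 chain trans to OLi) and the chair transition state of its silyl ketene acetal with the E-allyl unit (C11 equatorial, C12 axial) should set C3 and C4 in the anti relationship of the target, as a racemate, while forming the C1=C2 methylidene.

Step 9
Reactants: 17 rac-(2S,3R)-3-{[(tert-butyldiphenylsilyl)oxy]methyl}-2-(2,2-dimethoxyethyl)-4-methylidene-7-(2-methyl-1,3-dioxolan-2-yl)heptanoic acid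
Product: 19 (4S)-4-benzyl-3-[(2S,3R)-3-{[(tert-butyldiphenylsilyl)oxy]methyl}-2-(2,2-dimethoxyethyl)-4-methylidene-7-(2-methyl-1,3-dioxolan-2-yl)heptanoyl]-1,3-oxazolidin-2-one, via mixed pivalic anhydride 18 (not isolated)
Conditions: t-BuCOCl, Et3N, THF, −20 °C; then (S)-4-benzyl-1,3-oxazolidin-2-one, LiCl, rt; separation of the diastereomers on silica
Reagents that add atoms: (S)-4-benzyl-1,3-oxazolidin-2-one, O=C1OC[C@H](Cc2ccccc2)N1
Why: Acylation of the oxazolidinone through the mixed anhydride turns the two enantiomers into diastereomeric imides that differ at the two centres next to the auxiliary and should separate by chromatography, which secures the absolute configuration (C4 S, C3 R).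

Step 10
Reactants: 19 (4S)-4-benzyl-3-[(2S,3R)-3-{[(tert-butyldiphenylsilyl)oxy]methyl}-2-(2,2-dimethoxyethyl)-4-methylidene-7-(2-methyl-1,3-dioxolan-2-yl)heptanoyl]-1,3-oxazolidin-2-one
Product: 20 (2S,3R)-3-{[(tert-butyldiphenylsilyl)oxy]methyl}-2-(2,2-dimethoxyethyl)-4-methylidene-7-(2-methyl-1,3-dioxolan-2-yl)heptan-1-ol
Conditions: LiBH4, H2O (1 equiv), Et2O, 0 °C
Reagents that add atoms: none
Why: Reductive cleavage of the exocyclic imide carbonyl with LiBH4 should give the primary alcohol without epimerisation and return the auxiliary.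

Step 11
Reactants: 20 (2S,3R)-3-{[(tert-butyldiphenylsilyl)oxy]methyl}-2-(2,2-dimethoxyethyl)-4-methylidene-7-(2-methyl-1,3-dioxolan-2-yl)heptan-1-ol
Product: 21 (2S,3R)-3-{[(tert-butyldiphenylsilyl)oxy]methyl}-2-(2,2-dimethoxyethyl)-4-methylidene-7-(2-methyl-1,3-dioxolan-2-yl)heptanal
Conditions: Dess–Martin periodinane, NaHCO3, CH2Cl2, 0 °C → rt
Reagents that add atoms: none
Why: Buffered Dess–Martin oxidation should deliver the α-branched aldehyde without touching the C4 centre.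

Step 12
Reactants: 21 (2S,3R)-3-{[(tert-butyldiphenylsilyl)oxy]methyl}-2-(2,2-dimethoxyethyl)-4-methylidene-7-(2-methyl-1,3-dioxolan-2-yl)heptanal
Product: 22 tert-butyl{[(2R,3S)-3-ethynyl-5,5-dimethoxy-2-[5-(2-methyl-1,3-dioxolan-2-yl)pent-1-en-2-yl]pentyl]oxy}diphenylsilane
Conditions: dimethyl (1-diazo-2-oxopropyl)phosphonate, K2CO3, MeOH, 0 °C → rt
Reagents that add atoms: dimethyl (1-diazo-2-oxopropyl)phosphonate, COP(=O)(OC)C(=[N+]=[N-])C(C)=O
Why: Ohira–Bestmann (Seyferth–Gilbert) homologation turns the aldehyde carbon into C5 and adds C15 under carbonate conditions mild enough to keep the α-centre C4.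

Step 13
Reactants: 23 2-methylbut-3-yn-2-ol
Product: 24 4-iodo-2-methylbut-3-yn-2-ol
Conditions: N-iodosuccinimide, AgNO3 (cat.), acetone, rt
Reagents that add atoms: N-iodosuccinimide, O=C1CCC(=O)N1I
Why: Silver-catalysed electrophilic iodination of a terminal alkyne gives the 1-iodoalkyne.

Step 14
Reactants: 24 4-iodo-2-methylbut-3-yn-2-ol
Product: 25 (Z)-4-iodo-2-methylbut-3-en-2-ol
Conditions: 2-nitrobenzenesulfonylhydrazide, Et3N, THF–i-PrOH, rt
Reagents that add atoms: none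
Why: Diimide generated in the flask adds hydrogen syn to the iodoalkyne and should give the Z-alkenyl iodide without reducing the carbon–iodine bond.

Step 15
Reactants: 22 tert-butyl{[(2R,3S)-3-ethynyl-5,5-dimethoxy-2-[5-(2-methyl-1,3-dioxolan-2-yl)pent-1-en-2-yl]pentyl]oxy}diphenylsilane; 25 (Z)-4-iodo-2-methylbut-3-en-2-ol
Product: 26 (3Z,7S,8R)-8-{[(tert-butyldiphenylsilyl)oxy]methyl}-7-(2,2-dimethoxyethyl)-2-methyl-9-methylidene-12-(2-methyl-1,3-dioxolan-2-yl)dodec-3-en-5-yn-2-ol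
Conditions: PdCl2(PPh3)2 (cat.), CuI (cat.), Et3N, THF, rt
Reagents that add atoms: none
Why: Sonogashira coupling forms C15–C16 with retention of the Z geometry and tolerates the free tertiary alcohol at room temperature.

Step 16
Reactants: 26 (3Z,7S,8R)-8-{[(tert-butyldiphenylsilyl)oxy]methyl}-7-(2,2-dimethoxyethyl)-2-methyl-9-methylidene-12-(2-methyl-1,3-dioxolan-2-yl)dodec-3-en-5-yn-2-ol
Product: 27 methyl (2E,3S,4R)-4-{[(tert-butyldiphenylsilyl)oxy]methyl}-3-(2,2-dimethoxyethyl)-2-(5,5-dimethylfuran-2(5H)-ylidene)-5-methylidene-8-(2-methyl-1,3-dioxolan-2-yl)octanoate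
Conditions: PdCl2(MeCN)2 (5 mol %), p-benzoquinone (1.5 equiv), CO (1 atm), MeOH, −20 → 0 °C
Reagents that add atoms: carbon monoxide, [C-]#[O+]; methanol, CO
Why: Divalent palladium binds the C5≡C15 alkyne, the tertiary C18 hydroxyl adds anti to it at C15, and the resulting alkenylpalladium at C5 inserts CO and is cleaved by methanol to the ester and zerovalent palladium, which benzoquinone returns to the divalent state. The closest known reaction type is the palladium-catalysed oxidative cyclisation–methoxycarbonylation of alkynols, established for internal 4-yn-1-ols and for Z-2-en-4-yn-1-ols. The dihydrofuran ring (O19, C15–C18) closes in the 5-exo-dig mode. No stereocentre is created; the C5=C15 geometry (C14 trans to O19, C4 cis to O19) follows from anti oxypalladation and retention in the CO insertion. The step needs 5-exo instead of 6-endo attack and CO capture ahead of protonolysis: the cis C16=C17 tether and the gem-dimethyl group hold O19 over C15, the branched C4 shields C5 from oxygen, and the CO atmosphere at low temperature favours insertion. The quaternary C18 blocks aromatisation to a furan and the propargylic centre C4 is not involved.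

Step 17
Reactants: 27 methyl (2E,3S,4R)-4-{[(tert-butyldiphenylsilyl)oxy]methyl}-3-(2,2-dimethoxyethyl)-2-(5,5-dimethylfuran-2(5H)-ylidene)-5-methylidene-8-(2-methyl-1,3-dioxolan-2-yl)octanoate
Product: 28 (2E,3S,4R)-4-{[(tert-butyldiphenylsilyl)oxy]methyl}-3-(2,2-dimethoxyethyl)-2-(5,5-dimethylfuran-2(5H)-ylidene)-5-methylidene-8-(2-methyl-1,3-dioxolan-2-yl)octan-1-ol
Conditions: i-Bu2AlH, CH2Cl2, −78 °C; aq. potassium sodium tartrate (KNaC4H4O6) work-up; used directly
Reagents that add atoms: none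
Why: 1,2-Reduction of the β-alkoxy-acrylate-type ester by i-Bu2AlH at low temperature should give the allylic alcohol, the only other carbonyl-level groups being protected as acetals.

Step 18
Reactants: 28 (2E,3S,4R)-4-{[(tert-butyldiphenylsilyl)oxy]methyl}-3-(2,2-dimethoxyethyl)-2-(5,5-dimethylfuran-2(5H)-ylidene)-5-methylidene-8-(2-methyl-1,3-dioxolan-2-yl)octan-1-ol
Product: 29 (2E,3S,4R)-4-{[(tert-butyldiphenylsilyl)oxy]methyl}-3-(2,2-dimethoxyethyl)-2-(5,5-dimethylfuran-2(5H)-ylidene)-5-methylidene-8-(2-methyl-1,3-dioxolan-2-yl)octanal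
Conditions: MnO2 (excess), CH2Cl2, rt
Reagents that add atoms: none
Why: Neutral allylic oxidation with MnO2 converts the acid-sensitive allylic alcohol into the stable push–pull aldehyde at C14.

Step 19
Reactants: 29 (2E,3S,4R)-4-{[(tert-butyldiphenylsilyl)oxy]methyl}-3-(2,2-dimethoxyethyl)-2-(5,5-dimethylfuran-2(5H)-ylidene)-5-methylidene-8-(2-methyl-1,3-dioxolan-2-yl)octanal
Product: 30 (2E,3S,4R)-3-(2,2-dimethoxyethyl)-2-(5,5-dimethylfuran-2(5H)-ylidene)-4-(hydroxymethyl)-5-methylidene-8-(2-methyl-1,3-dioxolan-2-yl)octanal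
Conditions: n-Bu4NF–AcOH (1:1), THF, rt
Reagents that add atoms: none
Why: Acetic-acid-buffered fluoride removes the silyl ether at C11 without base-sensitive side reactions and leaves acetal, ketal and the conjugated aldehyde intact.

Step 20
Reactants: 30 (2E,3S,4R)-3-(2,2-dimethoxyethyl)-2-(5,5-dimethylfuran-2(5H)-ylidene)-4-(hydroxymethyl)-5-methylidene-8-(2-methyl-1,3-dioxolan-2-yl)octanal
Product: 32 (2R,3S)-3-[(1E)-1-(5,5-dimethylfuran-2(5H)-ylidene)-2-oxoethyl]-5,5-dimethoxy-2-[5-(2-methyl-1,3-dioxolan-2-yl)pent-1-en-2-yl]pentanoic acid, via dialdehyde 31 (not isolated)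
Conditions: TEMPO (cat.), PhI(OAc)2, MeCN–H2O, rt
Reagents that add atoms: water, O
Why: Oxoammonium oxidation takes the primary C11 alcohol through the aliphatic aldehyde and its hydrate to the acid, whereas the conjugated C14 aldehyde does not hydrate and should stay untouched.

Step 21
Reactants: 32 (2R,3S)-3-[(1E)-1-(5,5-dimethylfuran-2(5H)-ylidene)-2-oxoethyl]-5,5-dimethoxy-2-[5-(2-methyl-1,3-dioxolan-2-yl)pent-1-en-2-yl]pentanoic acid
Product: 33 (2R,3S)-3-[(1E)-1-(5,5-dimethylfuran-2(5H)-ylidene)-2-oxoethyl]-5-oxo-2-(6-oxohept-1-en-2-yl)pentanoic acid (CNP0150297.1)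
Conditions: aq. HCl (0.5 M), THF, 0 °C → rt
Reagents that add atoms: water, O
Why: Dilute-acid hydrolysis of the dimethyl acetal and the ketone dioxolane should free C13 and C9 under conditions mild enough for the vinylogous-ester aldehyde and the two stereocentres.

**Compound list**

1 | but-2-yne-1,4-diol | OCC#CCO | starting material
2 | 4-[(4-methoxybenzyl)oxy]but-2-yn-1-ol | OCC#CCOCc1ccc(OC)cc1 | intermediate
3 | cyclic alkenylalanate: sodium 2,2-bis(2-methoxyethoxy)-3-{[(4-methoxybenzyl)oxy]methyl}-2,5-dihydro-1,2-oxaluminol-2-uide | [Na+].COCCO[Al-]1(OCCOC)OCC=C1COCc1ccc(OC)cc1 | intermediate (not isolated)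
4 | (Z)-3-iodo-4-[(4-methoxybenzyl)oxy]but-2-en-1-ol | OC/C=C(\I)COCc1ccc(OC)cc1 | intermediate
5 | (Z)-tert-butyl({3-iodo-4-[(4-methoxybenzyl)oxy]but-2-en-1-yl}oxy)diphenylsilane | CC(C)(C)[Si](OC/C=C(\I)COCc1ccc(OC)cc1)(c1ccccc1)c1ccccc1 | intermediate
6 | 2-(3-chloropropyl)-2-methyl-1,3-dioxolane | CC1(CCCCl)OCCO1 | starting material
7 | [3-(2-methyl-1,3-dioxolan-2-yl)propyl]magnesium chloride | CC1(CCC[Mg]Cl)OCCO1 | intermediate (not isolated)
8 | [3-(2-methyl-1,3-dioxolan-2-yl)propyl]zinc chloride | CC1(CCC[Zn]Cl)OCCO1 | intermediate (not isolated)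
9 | (E)-tert-butyl{[3-{[(4-methoxybenzyl)oxy]methyl}-6-(2-methyl-1,3-dioxolan-2-yl)hex-2-en-1-yl]oxy}diphenylsilane | CC(C)(C)[Si](OC/C=C(\CCCC1(C)OCCO1)COCc1ccc(OC)cc1)(c1ccccc1)c1ccccc1 | intermediate
10 | (E)-2-{2-[(tert-butyldiphenylsilyl)oxy]ethylidene}-5-(2-methyl-1,3-dioxolan-2-yl)pentan-1-ol | OC/C(CCCC1(C)OCCO1)=C/CO[Si](c1ccccc1)(c1ccccc1)C(C)(C)C | intermediate
11 | methyl 4,4-dimethoxybutanoate | COC(=O)CCC(OC)OC | starting material
12 | 4,4-dimethoxybutanoic acid | OC(=O)CCC(OC)OC | intermediate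
13 | (E)-2-{2-[(tert-butyldiphenylsilyl)oxy]ethylidene}-5-(2-methyl-1,3-dioxolan-2-yl)pentyl 4,4-dimethoxybutanoate | COC(OC)CCC(=O)OC/C(CCCC1(C)OCCO1)=C/CO[Si](c1ccccc1)(c1ccccc1)C(C)(C)C | intermediate
14 | lithium E(O)-enolate of 13 (C12 chain trans to OLi) | COC(OC)C/C=C(/O[Li])OC/C(CCCC1(C)OCCO1)=C/CO[Si](c1ccccc1)(c1ccccc1)C(C)(C)C | intermediate (not isolated)
15 | (E)-trimethylsilyl ketene acetal of 13 | COC(OC)C/C=C(/O[Si](C)(C)C)OC/C(CCCC1(C)OCCO1)=C/CO[Si](c1ccccc1)(c1ccccc1)C(C)(C)C | intermediate (not isolated)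
16 | trimethylsilyl ester of rac-17 | C=C(CCCC1(C)OCCO1)[C@H](CO[Si](c1ccccc1)(c1ccccc1)C(C)(C)C)[C@H](CC(OC)OC)C(=O)O[Si](C)(C)C.C=C(CCCC1(C)OCCO1)[C@@H](CO[Si](c1ccccc1)(c1ccccc1)C(C)(C)C)[C@@H](CC(OC)OC)C(=O)O[Si](C)(C)C | intermediate (not isolated)
17 | rac-(2S,3R)-3-{[(tert-butyldiphenylsilyl)oxy]methyl}-2-(2,2-dimethoxyethyl)-4-methylidene-7-(2-methyl-1,3-dioxolan-2-yl)heptanoic acid | C=C(CCCC1(C)OCCO1)[C@H](CO[Si](c1ccccc1)(c1ccccc1)C(C)(C)C)[C@H](CC(OC)OC)C(O)=O.C=C(CCCC1(C)OCCO1)[C@@H](CO[Si](c1ccccc1)(c1ccccc1)C(C)(C)C)[C@@H](CC(OC)OC)C(O)=O | intermediate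
18 | mixed pivalic anhydride of rac-17 | C=C(CCCC1(C)OCCO1)[C@H](CO[Si](c1ccccc1)(c1ccccc1)C(C)(C)C)[C@H](CC(OC)OC)C(=O)OC(=O)C(C)(C)C.C=C(CCCC1(C)OCCO1)[C@@H](CO[Si](c1ccccc1)(c1ccccc1)C(C)(C)C)[C@@H](CC(OC)OC)C(=O)OC(=O)C(C)(C)C | intermediate (not isolated)
19 | (4S)-4-benzyl-3-[(2S,3R)-3-{[(tert-butyldiphenylsilyl)oxy]methyl}-2-(2,2-dimethoxyethyl)-4-methylidene-7-(2-methyl-1,3-dioxolan-2-yl)heptanoyl]-1,3-oxazolidin-2-one | C=C(CCCC1(C)OCCO1)[C@H](CO[Si](c1ccccc1)(c1ccccc1)C(C)(C)C)[C@H](CC(OC)OC)C(=O)N1[C@@H](Cc2ccccc2)COC1=O | intermediate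
20 | (2S,3R)-3-{[(tert-butyldiphenylsilyl)oxy]methyl}-2-(2,2-dimethoxyethyl)-4-methylidene-7-(2-methyl-1,3-dioxolan-2-yl)heptan-1-ol | C=C(CCCC1(C)OCCO1)[C@H](CO[Si](c1ccccc1)(c1ccccc1)C(C)(C)C)[C@H](CC(OC)OC)CO | intermediate
21 | (2S,3R)-3-{[(tert-butyldiphenylsilyl)oxy]methyl}-2-(2,2-dimethoxyethyl)-4-methylidene-7-(2-methyl-1,3-dioxolan-2-yl)heptanal | C=C(CCCC1(C)OCCO1)[C@H](CO[Si](c1ccccc1)(c1ccccc1)C(C)(C)C)[C@H](CC(OC)OC)C=O | intermediate
22 | tert-butyl{[(2R,3S)-3-ethynyl-5,5-dimethoxy-2-[5-(2-methyl-1,3-dioxolan-2-yl)pent-1-en-2-yl]pentyl]oxy}diphenylsilane | C=C(CCCC1(C)OCCO1)[C@H](CO[Si](c1ccccc1)(c1ccccc1)C(C)(C)C)[C@H](CC(OC)OC)C#C | intermediate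
23 | 2-methylbut-3-yn-2-ol | CC(C)(O)C#C | starting material
24 | 4-iodo-2-methylbut-3-yn-2-ol | CC(C)(O)C#CI | intermediate
25 | (Z)-4-iodo-2-methylbut-3-en-2-ol | CC(C)(O)/C=C\I | intermediate
26 | (3Z,7S,8R)-8-{[(tert-butyldiphenylsilyl)oxy]methyl}-7-(2,2-dimethoxyethyl)-2-methyl-9-methylidene-12-(2-methyl-1,3-dioxolan-2-yl)dodec-3-en-5-yn-2-ol (Z-enynol, precursor of the key step) | C=C(CCCC1(C)OCCO1)[C@H](CO[Si](c1ccccc1)(c1ccccc1)C(C)(C)C)[C@H](CC(OC)OC)C#C/C=C\C(C)(C)O | intermediate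
27 | methyl (2E,3S,4R)-4-{[(tert-butyldiphenylsilyl)oxy]methyl}-3-(2,2-dimethoxyethyl)-2-(5,5-dimethylfuran-2(5H)-ylidene)-5-methylidene-8-(2-methyl-1,3-dioxolan-2-yl)octanoate (product of the key step) | C=C(CCCC1(C)OCCO1)[C@H](CO[Si](c1ccccc1)(c1ccccc1)C(C)(C)C)[C@H](CC(OC)OC)/C(C(=O)OC)=C1/C=CC(C)(C)O1 | intermediate
28 | (2E,3S,4R)-4-{[(tert-butyldiphenylsilyl)oxy]methyl}-3-(2,2-dimethoxyethyl)-2-(5,5-dimethylfuran-2(5H)-ylidene)-5-methylidene-8-(2-methyl-1,3-dioxolan-2-yl)octan-1-ol | C=C(CCCC1(C)OCCO1)[C@H](CO[Si](c1ccccc1)(c1ccccc1)C(C)(C)C)[C@H](CC(OC)OC)/C(CO)=C1/C=CC(C)(C)O1 | intermediate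
29 | (2E,3S,4R)-4-{[(tert-butyldiphenylsilyl)oxy]methyl}-3-(2,2-dimethoxyethyl)-2-(5,5-dimethylfuran-2(5H)-ylidene)-5-methylidene-8-(2-methyl-1,3-dioxolan-2-yl)octanal | C=C(CCCC1(C)OCCO1)[C@H](CO[Si](c1ccccc1)(c1ccccc1)C(C)(C)C)[C@H](CC(OC)OC)/C(C=O)=C1/C=CC(C)(C)O1 | intermediate
30 | (2E,3S,4R)-3-(2,2-dimethoxyethyl)-2-(5,5-dimethylfuran-2(5H)-ylidene)-4-(hydroxymethyl)-5-methylidene-8-(2-methyl-1,3-dioxolan-2-yl)octanal | C=C(CCCC1(C)OCCO1)[C@H](CO)[C@H](CC(OC)OC)/C(C=O)=C1/C=CC(C)(C)O1 | intermediate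
31 | (2R,3S,4E)-3-(2,2-dimethoxyethyl)-4-(5,5-dimethylfuran-2(5H)-ylidene)-2-[5-(2-methyl-1,3-dioxolan-2-yl)pent-1-en-2-yl]pentanedial | C=C(CCCC1(C)OCCO1)[C@H](C=O)[C@H](CC(OC)OC)/C(C=O)=C1/C=CC(C)(C)O1 | intermediate (not isolated)
32 | (2R,3S)-3-[(1E)-1-(5,5-dimethylfuran-2(5H)-ylidene)-2-oxoethyl]-5,5-dimethoxy-2-[5-(2-methyl-1,3-dioxolan-2-yl)pent-1-en-2-yl]pentanoic acid | C=C(CCCC1(C)OCCO1)[C@H](C(=O)O)[C@H](CC(OC)OC)/C(C=O)=C1/C=CC(C)(C)O1 | intermediate
33 | (2R,3S)-3-[(1E)-1-(5,5-dimethylfuran-2(5H)-ylidene)-2-oxoethyl]-5-oxo-2-(6-oxohept-1-en-2-yl)pentanoic acid | C=C(CCCC(C)=O)[C@H](C(=O)O)[C@H](CC=O)/C(C=O)=C1/C=CC(C)(C)O1 | target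

**Step count.** Total: 21 steps. Longest linear sequence: 18 steps (from 1 through steps 1–5, 7–12 and 15–21).

**Steps most likely to fail**

Step 16. Capture of carbon monoxide may lose out to protonolysis of the alkenylpalladium intermediate, so that the ring closes without C14. Oxygen may also attack C5 in a 6-endo closure, and the acid released during turnover may exchange the dioxolane for a dimethyl ketal in methanol. Fallback: the two bonds would be made one after the other, setting out from 26. Iodoetherification (I2, NaHCO3, MeCN, 0 °C; 5-exo-dig, anti) should give tert-butyl{[(2R,3S)-3-[(E)-(5,5-dimethylfuran-2(5H)-ylidene)iodomethyl]-5,5-dimethoxy-2-[5-(2-methyl-1,3-dioxolan-2-yl)pent-1-en-2-yl]pentyl]oxy}diphenylsilane F1. Its alkenyl iodide would then be methoxycarbonylated with retention (PdCl2(PPh3)2 cat., CO 1 atm, MeOH, Et3N, 50 °C), which comes back to the route at 27.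

Step 8. Leakage of enolate geometry would erode the anti selectivity, and because the rearrangement gives no absolute control, half of the material is lost in step 9, where the separation may also be inefficient. Fallback: setting out from 13, the ester would be rearranged as a chiral boron enolate (enantioselective Ireland–Claisen rearrangement). The reagent would be the antipode of 2-bromo-4,5-diphenyl-1,3-bis{[3,5-bis(trifluoromethyl)phenyl]sulfonyl}-1,3,2-diazaborolidine matched to the (2S,3R) series, with Et3N in toluene–hexane at −78 → −20 °C. This should give (2S,3R)-3-{[(tert-butyldiphenylsilyl)oxy]methyl}-2-(2,2-dimethoxyethyl)-4-methylidene-7-(2-methyl-1,3-dioxolan-2-yl)heptanoic acid F2 as a single enantiomer. Reduction with LiAlH4 (THF, 0 °C) comes back to the route at 20.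

Step 20. The oxoammonium oxidant may fail to discriminate between the two carbonyl sites: the hydroxy aldehyde may close to a lactol that is oxidised to a lactone, or the electron-rich diene may be attacked. Fallback: the order of the end game would be inverted, setting out from 27.
- Buffered desilylation (n-Bu4NF–AcOH, THF) should give methyl (2E,3S,4R)-3-(2,2-dimethoxyethyl)-2-(5,5-dimethylfuran-2(5H)-ylidene)-4-(hydroxymethyl)-5-methylidene-8-(2-methyl-1,3-dioxolan-2-yl)octanoate F3.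
- TEMPO/PhI(OAc)2 in MeCN–H2O, with no aldehyde present, should give (2R,3S)-3-[(1E)-1-(5,5-dimethylfuran-2(5H)-ylidene)-2-methoxy-2-oxoethyl]-5,5-dimethoxy-2-[5-(2-methyl-1,3-dioxolan-2-yl)pent-1-en-2-yl]pentanoic acid F4.
- Excess i-Bu2AlH at −78 °C, with the acid held as its aluminium carboxylate, should reduce the ester to (2R,3S)-3-[(1E)-1-(5,5-dimethylfuran-2(5H)-ylidene)-2-hydroxyethyl]-5,5-dimethoxy-2-[5-(2-methyl-1,3-dioxolan-2-yl)pent-1-en-2-yl]pentanoic acid F5.
- Allylic oxidation with Dess–Martin periodinane (NaHCO3, CH2Cl2) comes back to the route at 32.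

Further compounds
F1 | step 16 | tert-butyl{[(2R,3S)-3-[(E)-(5,5-dimethylfuran-2(5H)-ylidene)iodomethyl]-5,5-dimethoxy-2-[5-(2-methyl-1,3-dioxolan-2-yl)pent-1-en-2-yl]pentyl]oxy}diphenylsilane | C=C(CCCC1(C)OCCO1)[C@H](CO[Si](c1ccccc1)(c1ccccc1)C(C)(C)C)[C@H](CC(OC)OC)/C(I)=C1/C=CC(C)(C)O1
F2 | step 8 | (2S,3R)-3-{[(tert-butyldiphenylsilyl)oxy]methyl}-2-(2,2-dimethoxyethyl)-4-methylidene-7-(2-methyl-1,3-dioxolan-2-yl)heptanoic acid (single enantiomer) | C=C(CCCC1(C)OCCO1)[C@H](CO[Si](c1ccccc1)(c1ccccc1)C(C)(C)C)[C@H](CC(OC)OC)C(O)=O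
F3 | step 20 | methyl (2E,3S,4R)-3-(2,2-dimethoxyethyl)-2-(5,5-dimethylfuran-2(5H)-ylidene)-4-(hydroxymethyl)-5-methylidene-8-(2-methyl-1,3-dioxolan-2-yl)octanoate | C=C(CCCC1(C)OCCO1)[C@H](CO)[C@H](CC(OC)OC)/C(C(=O)OC)=C1/C=CC(C)(C)O1
F4 | step 20 | (2R,3S)-3-[(1E)-1-(5,5-dimethylfuran-2(5H)-ylidene)-2-methoxy-2-oxoethyl]-5,5-dimethoxy-2-[5-(2-methyl-1,3-dioxolan-2-yl)pent-1-en-2-yl]pentanoic acid | C=C(CCCC1(C)OCCO1)[C@H](C(=O)O)[C@H](CC(OC)OC)/C(C(=O)OC)=C1/C=CC(C)(C)O1
F5 | step 20 | (2R,3S)-3-[(1E)-1-(5,5-dimethylfuran-2(5H)-ylidene)-2-hydroxyethyl]-5,5-dimethoxy-2-[5-(2-methyl-1,3-dioxolan-2-yl)pent-1-en-2-yl]pentanoic acid | C=C(CCCC1(C)OCCO1)[C@H](C(=O)O)[C@H](CC(OC)OC)/C(CO)=C1/C=CC(C)(C)O1
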